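**Retrosynthetic overview**
- The single ring is closed last, by ring-closing metathesis at C-4=C-5 of an acyclic octa-1,7-diene that already carries all four stereocenters and all acyl groups.
- Key disconnection C-6–C-1: an oxygen-bearing allyl carbanion (the (Z)-γ-methoxyallyl boron reagent from allyl methyl ether) adds through its methoxy-bearing carbon to a ketone carbon. This joins two carbons that are both normally electrophilic and sets C-1 and C-6 in one step.
- The ketone, BzOCH2–CO–CH(OAc)–CH(OBz)–CH=CH2, comes from C2-symmetric (3R,4R)-hexa-1,5-diene-3,4-diol, which supplies C-2 and C-3: monobenzoate, OH-directed epoxidation, acetate, benzoate opening, oxidation.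

Assumption: diol 1 is bought as such (a catalogue compound, otherwise made in three steps from D-mannitol).
Locants used below are those of the target: C-1 = C(OH)(CH2OBz), C-2 = CHOAc, C-3 = CHOBz, C-4=C-5, C-6 = CHOMe, C-7 = CH2OBz.

**Step 1**
Reactants: 1 (3R,4R)-hexa-1,5-diene-3,4-diol
Product: 3 (3R,4R)-4-hydroxyhexa-1,5-dien-3-yl benzoate, via cyclic orthobenzoate 2 (not isolated)
Conditions: PhC(OMe)3 (1.2 equiv), CSA (2 mol %), CH2Cl2, rt; then AcOH/H2O 4:1, rt
Reagents that add atoms: trimethyl orthobenzoate COC(OC)(OC)c1ccccc1; water O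
Why: Orthoester exchange gives the five-membered cyclic orthobenzoate, and its acid hydrolysis (via the dioxolan-2-ylium ion) gives one hydroxy benzoate only, because in the C2-symmetric diol both ring C–O bonds are equivalent; no stereocenter is touched.

**Step 2**
Reactants: 3 (3R,4R)-4-hydroxyhexa-1,5-dien-3-yl benzoate
Product: 4 (3R,4S)-4-hydroxy-4-[(2R)-oxiran-2-yl]but-1-en-3-yl benzoate (major erythro epimer, about 4:1 over the oxirane epimer)
Conditions: VO(acac)2 (3 mol %), t-BuOOH (1.5 equiv, decane), CH2Cl2, 0 °C to rt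
Reagents that add atoms: tert-butyl hydroperoxide CC(C)(C)OO
Why: Sharpless–Michaelson hydroxyl-directed epoxidation: the vanadate ester of the free C-2 hydroxyl delivers oxygen only to the adjacent vinyl group (the other vinyl sits next to a benzoate and reacts far more slowly), giving mainly the erythro epoxy alcohol; the new center is erased in step 5, so both epimers are carried on.

**Step 3**
Reactants: 4 (3R,4S)-4-hydroxy-4-[(2R)-oxiran-2-yl]but-1-en-3-yl benzoate
Product: 5 (3R,4S)-4-(acetyloxy)-4-[(2R)-oxiran-2-yl]but-1-en-3-yl benzoate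
Conditions: Ac2O, pyridine, DMAP (5 mol %), CH2Cl2, 0 °C
Reagents that add atoms: acetic anhydride CC(=O)OC(C)=O
Why: DMAP-catalysed acylation of the only free hydroxyl is faster than any benzoate migration, and the epoxide and stereocenters are inert to these conditions.

**Step 4**
Reactants: 5 (3R,4S)-4-(acetyloxy)-4-[(2R)-oxiran-2-yl]but-1-en-3-yl benzoate
Product: 6 (2R,3R,4R)-3-(acetyloxy)-2-hydroxyhex-5-ene-1,4-diyl dibenzoate (major C-1 epimer)
Conditions: BzOH (1.2 equiv), rac-(salen)Co(OAc) (5 mol %; salen = N,N'-bis(3,5-di-tert-butylsalicylidene)cyclohexane-1,2-diamine dianion, trivalent cobalt), iPr2NEt (10 mol %), TBME, rt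
Reagents that add atoms: benzoic acid OC(=O)c1ccccc1
Why: Jacobsen-type cobalt–salen-catalysed opening of a terminal epoxide by a carboxylic acid: benzoate attacks the unhindered CH2 terminus (SN2), the racemic catalyst serves both oxirane epimers, and the weakly acidic medium at room temperature keeps the C-2 acetate from migrating to the new C-1 hydroxyl.

**Step 5**
Reactants: 6 (2R,3R,4R)-3-(acetyloxy)-2-hydroxyhex-5-ene-1,4-diyl dibenzoate
Product: 7 (3S,4R)-3-(acetyloxy)-2-oxohex-5-ene-1,4-diyl dibenzoate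
Conditions: Dess–Martin periodinane (1.3 equiv), CH2Cl2, rt; brief Na2S2O3/NaHCO3 wash, used promptly
Reagents that add atoms: none
Why: Dess–Martin oxidation under non-basic conditions gives the α,α'-diacyloxy ketone (the same type as the stable keto-hexose peracetates) without E1cB loss of the β-benzoate or epimerization at C-2, and it merges both C-1 epimers into one compound.

**Step 6**
Reactants: 7 (3S,4R)-3-(acetyloxy)-2-oxohex-5-ene-1,4-diyl dibenzoate; 8 allyl methyl ether (3-methoxyprop-1-ene)
Product: 13 (3R,4S,5R,6S)-4-(acetyloxy)-5-[(benzoyloxy)methyl]-5-hydroxy-6-methoxyocta-1,7-dien-3-yl benzoate, via lithiated ether 9 (not isolated), via borate 10 (not isolated), via methoxyallylborane 11 (not isolated), via borinate 12 (not isolated)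
Conditions: 8 (2.0 equiv), s-BuLi (1.6 equiv), THF, −78 °C; (+)-Ipc2BOMe (1.6 equiv, from (−)-α-pinene), −78 °C; BF3·OEt2 (2.1 equiv), −78 °C; then 7, −78 to −40 °C; then pH 7 buffer (NaH2PO4/Na2HPO4), 30% H2O2, MeOH, 0 °C
Reagents that add atoms: none
Why: Proposed new method: the oxygen-chelated (Z)-γ-methoxyallyllithium 9 is trapped on boron at its CH2 end (10), BF3 removes methoxide to give the (Z)-γ-methoxyallylborane 11, and this adds through its methoxy-bearing carbon to the doubly α-acyloxy-activated ketone 7 in a closed Zimmerman–Traxler chair with the Z-methoxy group axial, the branched C-2 chain equatorial and the small CH2OBz arm axial, so that OMe at C-6 and OH at C-1 come out syn along the C-5–C-6–C-1–C-2 chain as in 14; the l-Ipc ligands select the chair that attacks the ketone face also favoured by the Cornforth/polar Felkin–Anh arrangement of the C-2 acetoxy group (matched double induction, C-1–OH anti to C-2–OAc), giving (1R,6S); the closest known reactions are Brown's γ-methoxyallylboration of aldehydes with this same reagent, the anti-selective additions of (Z)-γ-alkoxyallylboron reagents to α-alkoxy aldehydes, and allylboration of ketones with B-allyldiisopinocampheylborane, and the untested part is the use of the methoxyallyl reagent on a ketone.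

**Step 7**
Reactants: 13 (3R,4S,5R,6S)-4-(acetyloxy)-5-[(benzoyloxy)methyl]-5-hydroxy-6-methoxyocta-1,7-dien-3-yl benzoate
Product: 14 [(1R,2S,5R,6S)-6-(acetyloxy)-5-(benzoyloxy)-1-hydroxy-2-methoxycyclohex-3-en-1-yl]methyl benzoate
Conditions: second-generation Grubbs catalyst (H2IMes)(PCy3)Cl2Ru=CHPh (5 mol %), CH2Cl2 (5 mM), 40 °C
Reagents that add atoms: none
Why: Ring-closing olefin metathesis of the 1,7-diene closes the six-membered ring at C-4=C-5 with loss of ethene; the ruthenium carbene tolerates the esters, the ether and the free tertiary alcohol, and no stereocenter is involved.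

**Compound list**
1 | (3R,4R)-hexa-1,5-diene-3,4-diol | C=C[C@@H](O)[C@H](O)C=C | starting material
2 | (4R,5R)-4,5-diethenyl-2-methoxy-2-phenyl-1,3-dioxolane | COC1(c2ccccc2)O[C@H](C=C)[C@@H](C=C)O1 | intermediate
3 | (3R,4R)-4-hydroxyhexa-1,5-dien-3-yl benzoate | C=C[C@@H](OC(=O)c1ccccc1)[C@H](O)C=C | intermediate
4 | (3R,4S)-4-hydroxy-4-[(2R)-oxiran-2-yl]but-1-en-3-yl benzoate (major epimer) | C=C[C@@H](OC(=O)c1ccccc1)[C@H](O)[C@H]1CO1 | intermediate
5 | (3R,4S)-4-(acetyloxy)-4-[(2R)-oxiran-2-yl]but-1-en-3-yl benzoate (major epimer) | C=C[C@@H](OC(=O)c1ccccc1)[C@H](OC(C)=O)[C@H]1CO1 | intermediate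
6 | (2R,3R,4R)-3-(acetyloxy)-2-hydroxyhex-5-ene-1,4-diyl dibenzoate (major epimer) | C=C[C@@H](OC(=O)c1ccccc1)[C@H](OC(C)=O)[C@H](O)COC(=O)c1ccccc1 | intermediate
7 | (3S,4R)-3-(acetyloxy)-2-oxohex-5-ene-1,4-diyl dibenzoate | C=C[C@@H](OC(=O)c1ccccc1)[C@H](OC(C)=O)C(=O)COC(=O)c1ccccc1 | intermediate
8 | allyl methyl ether (3-methoxyprop-1-ene) | COCC=C | starting material
9 | (Z)-(3-methoxyprop-2-en-1-yl)lithium, oxygen-chelated | [Li]C/C=C\OC | intermediate
10 | lithium bis(l-isopinocampheyl)(methoxy)[(Z)-3-methoxyprop-2-en-1-yl]borate | [Li+].CO/C=C\C[B-](OC)([C@H]1C[C@H]2C[C@@H]([C@@H]1C)C2(C)C)[C@H]1C[C@H]2C[C@@H]([C@@H]1C)C2(C)C | intermediate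
11 | bis(l-isopinocampheyl)[(Z)-3-methoxyprop-2-en-1-yl]borane | CO/C=C\CB([C@H]1C[C@H]2C[C@@H]([C@@H]1C)C2(C)C)[C@H]1C[C@H]2C[C@@H]([C@@H]1C)C2(C)C | intermediate
12 | bis(l-isopinocampheyl)borinate ester of 13 at the C-1 oxygen | C=C[C@@H](OC(=O)c1ccccc1)[C@H](OC(C)=O)[C@@](OB([C@H]1C[C@H]2C[C@@H]([C@@H]1C)C2(C)C)[C@H]1C[C@H]2C[C@@H]([C@@H]1C)C2(C)C)(COC(=O)c1ccccc1)[C@@H](OC)C=C | intermediate
13 | (3R,4S,5R,6S)-4-(acetyloxy)-5-[(benzoyloxy)methyl]-5-hydroxy-6-methoxyocta-1,7-dien-3-yl benzoate | C=C[C@@H](OC(=O)c1ccccc1)[C@H](OC(C)=O)[C@@](O)(COC(=O)c1ccccc1)[C@@H](OC)C=C | intermediate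
14 | [(1R,2S,5R,6S)-6-(acetyloxy)-5-(benzoyloxy)-1-hydroxy-2-methoxycyclohex-3-en-1-yl]methyl benzoate | CO[C@H]1C=C[C@@H](OC(=O)c2ccccc2)[C@H](OC(C)=O)[C@@]1(O)COC(=O)c1ccccc1 | target

**Step count and risks**
Total step count: 7. Longest linear sequence: 7 (1 to 14).

Most likely to fail, first: step 6. The hindered Ipc2B reagent may add slowly to a ketone, and the ratio of C-1 epimers rests on the chair model. Fallback, setting out from 7 and 8 and coming back at 13: lithiate 8 with s-BuLi in THF at −78 °C and quench with Bu3SnCl to get tributyl[(Z)-3-methoxyprop-2-en-1-yl]stannane F1. Add F1 to 7 with BF3·OEt2 in CH2Cl2 at −78 °C and work up with aqueous KF. This is a Lewis-acid-promoted allylstannane addition through an open antiperiplanar transition state, with facial control by the C-2 acetoxy group alone (polar Felkin–Anh). It is expected to favour the same isomer 13 with lower selectivity, the isomers being separated at 13 or after ring closure.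

Second: step 4. The C-2 acetate could migrate to the freed C-1 hydroxyl, which would put the ketone at the wrong carbon after oxidation. Fallback, setting out from 4 and coming back at 7: silylate 4 with Et3SiCl and imidazole in CH2Cl2 to (3R,4S)-4-[(2R)-oxiran-2-yl]-4-(triethylsilyloxy)but-1-en-3-yl benzoate F2, which cannot pass an acyl group on. Open the epoxide as in step 4 (BzOH, rac-(salen)Co(OAc), TBME) to (2R,3R,4R)-2-hydroxy-3-(triethylsilyloxy)hex-5-ene-1,4-diyl dibenzoate F3. Oxidize with Dess–Martin periodinane to (3S,4R)-2-oxo-3-(triethylsilyloxy)hex-5-ene-1,4-diyl dibenzoate F4. Exchange the silyl ether directly for the acetate with Ac2O and Bi(OTf)3 (2 mol %) in MeCN at 0 °C, which gives 7.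

Third: step 7. Both vinyl groups are deactivated by allylic oxygen, one lies next to the fully substituted C-1, and the free C-1 hydroxyl with the C-6 methoxy group can tie up ruthenium. Fallback, setting out from 13 and coming back at 14: cap the tertiary hydroxyl with Me3SiOTf and 2,6-lutidine in CH2Cl2 at −78 °C to give the trimethylsilyl ether of 13 F5. Cyclize F5 with the second-generation Hoveyda–Grubbs catalyst (H2IMes)Cl2Ru=CH(C6H4-2-OiPr) in toluene at 80 °C to the trimethylsilyl ether of 14 F6. Remove the silyl group with citric acid in MeOH at rt to reach 14.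

**Further compounds**
F1 | step 6 | tributyl[(Z)-3-methoxyprop-2-en-1-yl]stannane | CCCC[Sn](CCCC)(CCCC)C/C=C\OC
F2 | step 4 | (3R,4S)-4-[(2R)-oxiran-2-yl]-4-(triethylsilyloxy)but-1-en-3-yl benzoate | C=C[C@@H](OC(=O)c1ccccc1)[C@H](O[Si](CC)(CC)CC)[C@H]1CO1
F3 | step 4 | (2R,3R,4R)-2-hydroxy-3-(triethylsilyloxy)hex-5-ene-1,4-diyl dibenzoate | C=C[C@@H](OC(=O)c1ccccc1)[C@H](O[Si](CC)(CC)CC)[C@H](O)COC(=O)c1ccccc1
F4 | step 4 | (3S,4R)-2-oxo-3-(triethylsilyloxy)hex-5-ene-1,4-diyl dibenzoate | C=C[C@@H](OC(=O)c1ccccc1)[C@H](O[Si](CC)(CC)CC)C(=O)COC(=O)c1ccccc1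
F5 | step 7 | trimethylsilyl ether of 13 at the tertiary hydroxyl | C=C[C@@H](OC(=O)c1ccccc1)[C@H](OC(C)=O)[C@@](O[Si](C)(C)C)(COC(=O)c1ccccc1)[C@@H](OC)C=C
F6 | step 7 | trimethylsilyl ether of 14 at the tertiary hydroxyl | CO[C@H]1C=C[C@@H](OC(=O)c2ccccc2)[C@H](OC(C)=O)[C@@]1(O[Si](C)(C)C)COC(=O)c1ccccc1
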